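**Retrosynthetic overview**

1. Locants: cyclopenta[b]chromene part primed (C1', C2' = cyclopentane CH2; C3a' = O–CH; O4'; C9' = CH–isobutyl; C9a' = C–CH3), cyclohexene part unprimed (C1 = spiro carbon, C2=C3(iPr), C6–CH3).
2. Endgame: both CHO groups by double Vilsmeier–Haack formylation of the 5',7'-diol; benzyl ethers off; C2=C3 from a C2 ketone through its enol triflate; reductive removal of a phenylthio group on C1' and of two aryl bromines.
3. Key disconnection: C1'–C9a' and C3a'–C1, a formal (3+2) cycloaddition of the enol ether C9a'=C3a' of a 4H-chromene with a three-carbon 1,3-zwitterion equivalent (thionium at C1', silyl enol ether at C1), the open form of a donor–acceptor cyclopropane made from (S)-pulegone.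
4. Enabling feature: C3a' is an acetal-level CH between O4' and quaternary C9a', so C9a'=C3a' can be an enol ether that is nucleophilic at C9a' and becomes an oxocarbenium ion at C3a'. The spiro carbon C1 is flanked by C2, which as a ketone makes C1 an enol carbon, and C1' tolerates a removable sulfur donor.
5. Ring order: arene bought; pyran ring by organocatalytic Friedel–Crafts/hemiacetalisation (sets C9'); cyclohexane ring from pulegone (carries C6); cyclopentane last, in the key step (sets C9a', C3a', C1).

Key step: step 10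

Remark: the sense of induction in step 2 is assigned from the usual shielding model of the (S)-diarylprolinol silyl ether iminium ion (the (R)-catalyst would be used if it proved opposite); every stereocentre described as a mixture is removed later in the route.

**Route**

Step 1
Reactants: 1 3-methylbutanal
Product: 2 (E)-5-methylhex-2-enal
Conditions: Ph3P=CHCHO (0.9 equiv), PhMe, 80 °C
Reagents that add atoms: (triphenylphosphoranylidene)acetaldehyde, O=CC=P(c1ccccc1)(c1ccccc1)c1ccccc1
Why: Wittig olefination with a formyl-stabilised ylide, which should give the (E)-enal.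

Step 2
Reactants: 2 (E)-5-methylhex-2-enal; 3 3,5-bis(benzyloxy)phenol
Product: 4 (4R)-5,7-bis(benzyloxy)-4-(2-methylpropyl)chroman-2-ol (both anomers)
Conditions: (S)-α,α-diphenylprolinol trimethylsilyl ether (20 mol %), PhCO2H (20 mol %), PhMe, 0 °C to rt
Reagents that add atoms: none
Why: Organocatalytic Friedel–Crafts alkylation/hemiacetalisation, in which the phenol carbon ortho to OH adds to the β-carbon of the iminium ion of 2 on the face not covered by the CPh2(OSiMe3) group, which should set C4 as (R), and the ortho adduct is drained as the cyclic hemiacetal.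

Step 3
Reactants: 4 (4R)-5,7-bis(benzyloxy)-4-(2-methylpropyl)chroman-2-ol
Product: 5 (4R)-5,7-bis(benzyloxy)-4-(2-methylpropyl)chroman-2-one
Conditions: PhI(OAc)2, TEMPO (10 mol %), CH2Cl2, rt
Reagents that add atoms: none
Why: Oxoammonium (TEMPO) oxidation of a lactol to the lactone, which does not touch the benzylic stereocentre.

Step 4
Reactants: 5 (4R)-5,7-bis(benzyloxy)-4-(2-methylpropyl)chroman-2-one
Product: 6 (3R,4R)-5,7-bis(benzyloxy)-3-methyl-4-(2-methylpropyl)chroman-2-one (trans)
Conditions: LiN(SiMe3)2, THF, -78 °C; MeI, -78 to -40 °C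
Reagents that add atoms: iodomethane, CI
Why: Lactone enolate alkylation, with methyl entering anti to the neighbouring isobutyl group (the C3 configuration is lost again in step 7).

Step 5
Reactants: 6 (3R,4R)-5,7-bis(benzyloxy)-3-methyl-4-(2-methylpropyl)chroman-2-one
Product: 7 (3R,4R)-5,7-bis(benzyloxy)-6,8-dibromo-3-methyl-4-(2-methylpropyl)chroman-2-one
Conditions: NBS (2.1 equiv), MeCN, 0 °C, dark
Reagents that add atoms: N-bromosuccinimide, O=C1CCC(=O)N1Br
Why: Electrophilic aromatic bromination at the only two free ring positions, which blocks the arene as a Friedel–Crafts nucleophile in step 10.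

Step 6
Reactants: 7 (3R,4R)-5,7-bis(benzyloxy)-6,8-dibromo-3-methyl-4-(2-methylpropyl)chroman-2-one
Product: 8 (3R,4R)-5,7-bis(benzyloxy)-6,8-dibromo-3-methyl-4-(2-methylpropyl)chroman-2-ol (both anomers)
Conditions: i-Bu2AlH, CH2Cl2, -78 °C; aq. potassium sodium tartrate
Reagents that add atoms: none
Why: Half-reduction of a lactone by i-Bu2AlH at low temperature stops at the aluminium hemiacetal, which gives the lactol on work-up.

Step 7
Reactants: 8 (3R,4R)-5,7-bis(benzyloxy)-6,8-dibromo-3-methyl-4-(2-methylpropyl)chroman-2-ol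
Product: 9 (4R)-5,7-bis(benzyloxy)-6,8-dibromo-3-methyl-4-(2-methylpropyl)-4H-chromene
Conditions: MsCl, Et3N, CH2Cl2, 0 °C to rt
Reagents that add atoms: none
Why: Mesylation of the lactol and E1-type loss of methanesulfonate through the aryloxocarbenium ion, which can only lose the C3 proton and so should give the trisubstituted enol ether without touching C4.

Step 8
Reactants: 10 (S)-pulegone
Product: 13 (3S)-3-methyl-2-methylidene-6-(propan-2-ylidene)cyclohexan-1-one, via Mannich base 11 (not isolated), via trimethylammonium iodide 12 (not isolated)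
Conditions: LiN(iPr)2, THF, -78 °C; CH2=NMe2 I, -78 °C to rt; MeI, Et2O, rt; aq. NaHCO3, CH2Cl2, rt
Reagents that add atoms: N,N-dimethylmethyleneiminium iodide, C=[N+](C)C.[I-]
Why: α-Methylenation through a Mannich base: kinetic deprotonation at the α'-methylene, Mannich reaction with the iminium salt, N-methylation and bicarbonate-induced elimination of trimethylamine, conditions too mild to enolise the methyl-bearing stereocentre.

Step 9
Reactants: 13 (3S)-3-methyl-2-methylidene-6-(propan-2-ylidene)cyclohexan-1-one; 14 methoxymethyl phenyl sulfide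
Product: 15 {[(3S)-2-[2-methoxy-2-(phenylsulfanyl)ethyl]-3-methyl-6-(propan-2-ylidene)cyclohex-1-en-1-yl]oxy}trimethylsilane (both acetal epimers)
Conditions: 14, n-BuLi, THF, -78 to -30 °C; DMPU, then 13, -78 °C; Me3SiCl, Et3N, -78 to 0 °C
Reagents that add atoms: chlorotrimethylsilane, C[Si](C)(C)Cl
Why: Conjugate addition of the sulfur- and oxygen-stabilised carbanion to the unhindered exocyclic methylene (at -78 °C it should outrun γ-deprotonation) and O-silylation of the dienolate, which fixes the enol double bond toward the future spiro carbon.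

Step 10
Reactants: 9 (4R)-5,7-bis(benzyloxy)-6,8-dibromo-3-methyl-4-(2-methylpropyl)-4H-chromene; 15 {[(3S)-2-[2-methoxy-2-(phenylsulfanyl)ethyl]-3-methyl-6-(propan-2-ylidene)cyclohex-1-en-1-yl]oxy}trimethylsilane
Product: 17 5',7'-bis(benzyloxy)-6',8'-dibromo-6,9a'-dimethyl-9'-(2-methylpropyl)-1'-(phenylsulfanyl)-3-(propan-2-ylidene)-1',2',9',9a'-tetrahydro-3a'H-spiro[cyclohexane-1,3'-cyclopenta[b]chromen]-2-one (both C1' epimers; C1 C3a' C6 C9' C9a' as in 22), via thio-substituted spirocyclopropyl enone 16 (not isolated)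
Conditions: 15, Me3SiOTf (0.3 equiv), 2,6-di-tert-butyl-4-methylpyridine (0.4 equiv), 4 Å MS, CH2Cl2, -78 °C; then 9, -78 to -20 °C
Reagents that add atoms: none
Why: Proposed new method: Me3SiOTf removes methoxide from the O,S-acetal of 15 (as Me3SiOMe) and the phenylthio-stabilised carbenium ion at C1' is first captured by its own dienol silane to give the donor–acceptor cyclopropane 16, which the silyl triflate re-opens reversibly to the same thionium/silyl dienol ether pair; the β-carbon C9a' of the enol ether of 9 then attacks C1', and the aryloxocarbenium ion so formed at C3a' is trapped by the tethered enol silane carbon, releasing the ketone and Me3SiOTf. The closest known reaction type is the Lewis acid-mediated formal (3+2) cycloaddition of 2-heteroatom-substituted acylcyclopropanes with enol ethers, here coupled to an in situ Mukaiyama-type formation of the cyclopropane from an acyclic precursor. The cyclopentane closes by a 5-(enolexo)-exo-trig attack on the oxocarbenium carbon, and since the tether sits on C9a' the ring fusion can only be cis. C9a' is set by approach of the electrophile anti to the pseudoaxial isobutyl group on C9', C3a' follows from the cis closure, the spiro carbon is set by bond formation on the enol face anti to the adjacent pseudoaxial C6 methyl group (the sp2 isopropylidene carbon adds no opposing bias), and C1' is formed as a mixture that step 11 erases. The step needs chemoselectivity for the enol ether over the electron-rich arene (secured by the two bromines on the only free ring positions), carbon attack of the dienol silane at C1 (secured by the five-membered ring against seven- or eight-membered alternatives), and absence of protic acid (secured by the hindered pyridine).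

Step 11
Reactants: 17 phenylthio dibromo spiro-enone from step 10
Product: 18 5',7'-bis(benzyloxy)-6,9a'-dimethyl-9'-(2-methylpropyl)-3-(propan-2-yl)-1',2',9',9a'-tetrahydro-3a'H-spiro[cyclohexane-1,3'-cyclopenta[b]chromen]-2-one (both C3 epimers)
Conditions: Bu3SnH (excess), AIBN (portions), PhMe, 110 °C; then H2O
Reagents that add atoms: none
Why: Radical chain reduction with tin hydride, which should abstract bromine from both aryl bromides, add in the 1,4 sense to the isopropylidene enone (the tin enolate gives the saturated ketone on work-up) and, more slowly, cleave the secondary alkyl phenyl sulfide homolytically.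

Step 12
Reactants: 18 spiro-ketone from step 11
Product: 19 5',7'-bis(benzyloxy)-6,9a'-dimethyl-9'-(2-methylpropyl)-3-(propan-2-yl)-1',2',9',9a'-tetrahydro-3a'H-spiro[cyclohex-2-ene-1,3'-cyclopenta[b]chromen]-2-yl trifluoromethanesulfonate
Conditions: KN(SiMe3)2, THF, -78 °C; PhNTf2, -78 to 0 °C; dilute aq. HCl wash
Reagents that add atoms: N-phenylbis(trifluoromethanesulfonimide), O=S(=O)(N(c1ccccc1)S(=O)(=O)C(F)(F)F)C(F)(F)F
Why: Enol triflate formation: the ketone can enolise only toward the isopropyl-bearing carbon because its other α-carbon is the quaternary spiro centre, so O-triflation of the potassium enolate should give a single regioisomer and remove the C3 epimer mixture.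

Step 13
Reactants: 19 enol triflate from step 12
Product: 20 5',7'-bis(benzyloxy)-6,9a'-dimethyl-9'-(2-methylpropyl)-3-(propan-2-yl)-1',2',9',9a'-tetrahydro-3a'H-spiro[cyclohex-2-ene-1,3'-cyclopenta[b]chromene]
Conditions: Pd(OAc)2 (5 mol %), PPh3 (10 mol %), n-Bu3N, HCO2H, DMF, 60 °C
Reagents that add atoms: none
Why: Palladium-catalysed formate reduction of a vinyl triflate (oxidative addition to zerovalent palladium, decarboxylation of the formate, reductive elimination), which replaces OTf by H with the double bond fixed at C2=C3.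

Step 14
Reactants: 20 bis(benzyl ether) from step 13
Product: 21 (1R,3a'S,6S,9'R,9a'R)-6,9a'-dimethyl-9'-(2-methylpropyl)-3-(propan-2-yl)-1',2',9',9a'-tetrahydro-3a'H-spiro[cyclohex-2-ene-1,3'-cyclopenta[b]chromene]-5',7'-diol
Conditions: BCl3, C6HMe5, CH2Cl2, -78 °C; MeOH, then aq. NaHCO3
Reagents that add atoms: none
Why: Lewis acid-mediated cleavage of aryl benzyl ethers with pentamethylbenzene as a non-basic benzyl cation scavenger, conditions under which the trisubstituted alkene and the secondary alkyl aryl ether of the pyran ring should survive.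

Step 15
Reactants: 21 diol from step 14
Product: 22 (1R,3a'S,6S,9'R,9a'R)-5',7'-dihydroxy-6,9a'-dimethyl-9'-(2-methylpropyl)-3-(propan-2-yl)-1',2',9',9a'-tetrahydro-3a'H-spiro[cyclohex-2-ene-1,3'-cyclopenta[b]chromene]-6',8'-dicarbaldehyde (CNP0121396.2)
Conditions: POCl3, DMF, MeCN, 0 °C to rt; then H2O, 50 °C
Reagents that add atoms: N,N-dimethylformamide, CN(C)C=O; water, O
Why: Double Vilsmeier–Haack formylation at the two remaining ring positions, each activated by three oxygen donors, with the free phenols making the second formylation possible and hydrolysis of the iminium salts giving the dialdehyde.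

**Compound list**

1 | 3-methylbutanal | CC(C)CC=O | starting material
2 | (E)-5-methylhex-2-enal | CC(C)C/C=C/C=O | intermediate
3 | 3,5-bis(benzyloxy)phenol | Oc1cc(OCc2ccccc2)cc(OCc2ccccc2)c1 | starting material
4 | (4R)-5,7-bis(benzyloxy)-4-(2-methylpropyl)chroman-2-ol, both anomers | CC(C)C[C@H]1c2c(OCc3ccccc3)cc(OCc3ccccc3)cc2OC(O)C1 | intermediate
5 | (4R)-5,7-bis(benzyloxy)-4-(2-methylpropyl)chroman-2-one | CC(C)C[C@H]1c2c(OCc3ccccc3)cc(OCc3ccccc3)cc2OC(=O)C1 | intermediate
6 | (3R,4R)-5,7-bis(benzyloxy)-3-methyl-4-(2-methylpropyl)chroman-2-one | CC(C)C[C@H]1c2c(OCc3ccccc3)cc(OCc3ccccc3)cc2OC(=O)[C@@H]1C | intermediate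
7 | (3R,4R)-5,7-bis(benzyloxy)-6,8-dibromo-3-methyl-4-(2-methylpropyl)chroman-2-one | CC(C)C[C@H]1c2c(OCc3ccccc3)c(Br)c(OCc3ccccc3)c(Br)c2OC(=O)[C@@H]1C | intermediate
8 | (3R,4R)-5,7-bis(benzyloxy)-6,8-dibromo-3-methyl-4-(2-methylpropyl)chroman-2-ol, both anomers | CC(C)C[C@H]1c2c(OCc3ccccc3)c(Br)c(OCc3ccccc3)c(Br)c2OC(O)[C@@H]1C | intermediate
9 | (4R)-5,7-bis(benzyloxy)-6,8-dibromo-3-methyl-4-(2-methylpropyl)-4H-chromene | CC(C)C[C@H]1c2c(OCc3ccccc3)c(Br)c(OCc3ccccc3)c(Br)c2OC=C1C | intermediate
10 | (S)-pulegone, (5S)-5-methyl-2-(propan-2-ylidene)cyclohexan-1-one | CC(C)=C1CC[C@H](C)CC1=O | starting material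
11 | Mannich base, (3S)-2-[(dimethylamino)methyl]-3-methyl-6-(propan-2-ylidene)cyclohexan-1-one, C2 epimers | CN(C)CC1C(=O)C(=C(C)C)CC[C@@H]1C | intermediate
12 | trimethylammonium iodide of 11 | C[N+](C)(C)CC1C(=O)C(=C(C)C)CC[C@@H]1C.[I-] | intermediate
13 | (3S)-3-methyl-2-methylidene-6-(propan-2-ylidene)cyclohexan-1-one | C=C1C(=O)C(=C(C)C)CC[C@@H]1C | intermediate
14 | methoxymethyl phenyl sulfide | COCSc1ccccc1 | starting material
15 | {[(3S)-2-[2-methoxy-2-(phenylsulfanyl)ethyl]-3-methyl-6-(propan-2-ylidene)cyclohex-1-en-1-yl]oxy}trimethylsilane, acetal epimers | COC(Sc1ccccc1)CC1=C(O[Si](C)(C)C)C(=C(C)C)CC[C@@H]1C | intermediate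
16 | (8S)-8-methyl-1-(phenylsulfanyl)-5-(propan-2-ylidene)spiro[2.5]octan-4-one, mixture at the two cyclopropane stereocentres | O=C1C(=C(C)C)CC[C@H](C)C12CC2Sc1ccccc1 | intermediate
17 | 5',7'-bis(benzyloxy)-6',8'-dibromo-6,9a'-dimethyl-9'-(2-methylpropyl)-1'-(phenylsulfanyl)-3-(propan-2-ylidene)-1',2',9',9a'-tetrahydro-3a'H-spiro[cyclohexane-1,3'-cyclopenta[b]chromen]-2-one, C1' epimers, other stereocentres as in 22 | CC(C)C[C@H]1c2c(OCc3ccccc3)c(Br)c(OCc3ccccc3)c(Br)c2O[C@H]2[C@]1(C)C(Sc1ccccc1)C[C@@]21C(=O)C(=C(C)C)CC[C@@H]1C | intermediate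
18 | 5',7'-bis(benzyloxy)-6,9a'-dimethyl-9'-(2-methylpropyl)-3-(propan-2-yl)-1',2',9',9a'-tetrahydro-3a'H-spiro[cyclohexane-1,3'-cyclopenta[b]chromen]-2-one, C3 epimers, other stereocentres as in 22 | CC(C)C[C@H]1c2c(OCc3ccccc3)cc(OCc3ccccc3)cc2O[C@H]2[C@]1(C)CC[C@@]21C(=O)C(C(C)C)CC[C@@H]1C | intermediate
19 | enol triflate of 18, spiro[cyclohex-2-ene-1,3'-cyclopenta[b]chromen]-2-yl trifluoromethanesulfonate, stereocentres as in 22 | CC(C)C[C@H]1c2c(OCc3ccccc3)cc(OCc3ccccc3)cc2O[C@H]2[C@]1(C)CC[C@@]21C(OS(=O)(=O)C(F)(F)F)=C(C(C)C)CC[C@@H]1C | intermediate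
20 | 5',7'-bis(benzyl) ether of 21 | CC(C)C[C@H]1c2c(OCc3ccccc3)cc(OCc3ccccc3)cc2O[C@H]2[C@]1(C)CC[C@@]21C=C(C(C)C)CC[C@@H]1C | intermediate
21 | (1R,3a'S,6S,9'R,9a'R)-6,9a'-dimethyl-9'-(2-methylpropyl)-3-(propan-2-yl)-1',2',9',9a'-tetrahydro-3a'H-spiro[cyclohex-2-ene-1,3'-cyclopenta[b]chromene]-5',7'-diol | CC(C)C[C@H]1c2c(O)cc(O)cc2O[C@H]2[C@]1(C)CC[C@@]21C=C(C(C)C)CC[C@@H]1C | intermediate
22 | (1R,3a'S,6S,9'R,9a'R)-5',7'-dihydroxy-6,9a'-dimethyl-9'-(2-methylpropyl)-3-(propan-2-yl)-1',2',9',9a'-tetrahydro-3a'H-spiro[cyclohex-2-ene-1,3'-cyclopenta[b]chromene]-6',8'-dicarbaldehyde | CC(C)C[C@H]1c2c(O)c(C=O)c(O)c(C=O)c2O[C@H]2[C@]1(C)CC[C@@]21C=C(C(C)C)CC[C@@H]1C | target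

**Step count and risks**

Total step count: 15. Longest linear sequence: 13 steps (steps 1–7, then 10–15).

Steps most likely to fail:

Step 10 (proposed new method). The bimolecular attack of the hindered enol ether carbon on the thionium ion may be too slow, so that the re-opened cyclopropane is lost by proton loss to a vinyl sulfide; facial selectivity at the spiro carbon may also be poor. The fallback sets out from lactone 6 and dienone 13 and returns at ketone 18. Dienone 13 would be cyclopropanated at its exocyclic methylene with dimethylsulfoxonium methylide (Me3S(O)I, NaH, DMSO) to the spirocyclopropyl enone F1. In situ tert-butyldimethylsilyl iodide (t-BuMe2SiCl, NaI, Et3N, MeCN) would open it by homoconjugate addition to the iodoethyl dienol silane F2. The lithium enolate of 6 (LiN(SiMe3)2, THF/DMPU, -78 °C) would be alkylated by F2 anti to the isobutyl group to give the quaternary lactone F3. Reductive acetylation (i-Bu2AlH, then Ac2O, pyridine, DMAP) would give the lactol acetate F4, and BF3·OEt2 (CH2Cl2, -78 °C) would close the cyclopentane by intramolecular Mukaiyama-type addition to the oxocarbenium ion, giving the spiro-enone F5. F5 would be reduced to 18 under the conditions of step 11.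

Step 15. The second formylation may stall on the deactivated monoaldehyde, or the acidic iminium hydrolysis may isomerise or hydrate the trisubstituted alkene. The fallback sets out from 20 and returns at 22. NBS (MeCN, 0 °C) would brominate the two free ring positions of 20 to the dibromide F7. Double bromine–lithium exchange (t-BuLi, THF, -78 °C) and a DMF quench would give the bis(benzyloxy) dialdehyde F8, and BCl3/pentamethylbenzene (-78 °C) would then remove the benzyl groups to give 22.

Step 2. The arene may alkylate para to the free hydroxyl (an adduct that cannot cyclise), or enantiofacial discrimination with the aliphatic enal may be low. The fallback sets out from phenol 3 and returns at lactone 5. Hydroarylation/lactonisation of ethyl propiolate with 3 (Pd(OAc)2, CF3CO2H, CH2Cl2) would give 5,7-bis(benzyloxy)coumarin F6. Copper-catalysed asymmetric conjugate addition of i-BuMgBr (CuBr·SMe2, a chiral ferrocenyl diphosphine of the Josiphos family chosen for the (R) centre, t-BuOMe, -72 °C) would then deliver 5.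

Further compounds
F1 | step 10 | (8S)-8-methyl-5-(propan-2-ylidene)spiro[2.5]octan-4-one | O=C1C(=C(C)C)CC[C@H](C)C12CC2
F2 | step 10 | tert-butyl{[(3S)-2-(2-iodoethyl)-3-methyl-6-(propan-2-ylidene)cyclohex-1-en-1-yl]oxy}dimethylsilane | ICCC1=C(O[Si](C)(C)C(C)(C)C)C(=C(C)C)CC[C@@H]1C
F3 | step 10 | (3R,4S)-5,7-bis(benzyloxy)-3-methyl-4-(2-methylpropyl)-3-{2-[(6S)-2-(tert-butyldimethylsilyloxy)-6-methyl-3-(propan-2-ylidene)cyclohex-1-en-1-yl]ethyl}chroman-2-one | CC(C)C[C@H]1c2c(OCc3ccccc3)cc(OCc3ccccc3)cc2OC(=O)[C@]1(C)CCC1=C(O[Si](C)(C)C(C)(C)C)C(=C(C)C)CC[C@@H]1C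
F4 | step 10 | lactol acetate of F3 (2-acetoxychroman, both anomers) | CC(C)C[C@H]1c2c(OCc3ccccc3)cc(OCc3ccccc3)cc2OC(OC(C)=O)[C@]1(C)CCC1=C(O[Si](C)(C)C(C)(C)C)C(=C(C)C)CC[C@@H]1C
F5 | step 10 | 5',7'-bis(benzyloxy)-6,9a'-dimethyl-9'-(2-methylpropyl)-3-(propan-2-ylidene)-1',2',9',9a'-tetrahydro-3a'H-spiro[cyclohexane-1,3'-cyclopenta[b]chromen]-2-one, stereocentres as in 22 | CC(C)C[C@H]1c2c(OCc3ccccc3)cc(OCc3ccccc3)cc2O[C@H]2[C@]1(C)CC[C@@]21C(=O)C(=C(C)C)CC[C@@H]1C
F6 | step 2 | 5,7-bis(benzyloxy)-2H-chromen-2-one | O=C1C=Cc2c(OCc3ccccc3)cc(OCc3ccccc3)cc2O1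
F7 | step 15 | 6',8'-dibromo derivative of 20 | CC(C)C[C@H]1c2c(OCc3ccccc3)c(Br)c(OCc3ccccc3)c(Br)c2O[C@H]2[C@]1(C)CC[C@@]21C=C(C(C)C)CC[C@@H]1C
F8 | step 15 | 5',7'-bis(benzyl) ether of 22 | CC(C)C[C@H]1c2c(OCc3ccccc3)c(C=O)c(OCc3ccccc3)c(C=O)c2O[C@H]2[C@]1(C)CC[C@@]21C=C(C(C)C)CC[C@@H]1C
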